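The whole design rests on reading the tertiary α-ketol C1(OH)–C1'(=O) on the cyclopentene ring (C1–C5) as the product of a ring contraction: C1' was once a ring carbinol carbon sitting between C1 and C5 of a six-membered ortho-quinol. In one operation, epoxidation of the quinol enol ether and a semipinacol 1,2-shift of the ring carbonyl carbon (the future C5) form the C1–C5 and C2–O bonds, close the five-membered ring, expel C1' as the tridecanoyl ketone and set C1 and C2. The precursor is (6R)-6-dodecyl-6-hydroxy-5-(4-methoxybenzyloxy)cyclohexa-2,4-dienone, made by asymmetric hydroxylative dearomatisation of a mono-protected 2-dodecylresorcinol.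

Key step: step 5

Assumption: the sense of induction of the chiral iodane in step 4 cannot be predicted for this phenol; the antipode that delivers the 6R dienone is meant (drawn here as the (R)-biaryl) and is to be confirmed on first use.

Numbering: target atoms are C1 (quaternary carbinol), C1' (side-chain carbonyl), C2 (CHOH), C3=C4 and C5 (CHOAc). Dienone 8 and epoxide 9 are discussed with cyclohexadienone numbering (C1 carbonyl, C4=C5 enol ether, C6 carbinol).

Handling: 8 and 10 are kept cold and carried on without storage, because 8 can dimerise by [4+2] cycloaddition and 10 is a β-hydroxy-1,3-diketone open to retro-aldol cleavage under base.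

Step 1
Reactants: 1 1,3-dimethoxybenzene; 2 1-bromododecane
Product: 4 2-dodecyl-1,3-dimethoxybenzene, via 2,6-dimethoxyphenyllithium 3 (not isolated)
Conditions: n-BuLi, THF, 0 °C → rt; then 1-bromododecane, 0 °C → rt
Reagents that add atoms: none
Why: Directed ortho-metalation followed by SN2 alkylation: both methoxy groups direct lithiation to the carbon between them, and the aryllithium displaces bromide from the primary halide.

Step 2
Reactants: 4 2-dodecyl-1,3-dimethoxybenzene
Product: 5 2-dodecylbenzene-1,3-diol
Conditions: BBr3, CH2Cl2, −78 °C → rt; H2O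
Reagents that add atoms: none
Why: Lewis-acid demethylation of aryl methyl ethers: BBr3 should cleave both O–CH3 bonds and leave the alkyl chain untouched.

Step 3
Reactants: 5 2-dodecylbenzene-1,3-diol; 6 4-methoxybenzyl chloride
Product: 7 2-dodecyl-3-[(4-methoxyphenyl)methoxy]phenol
Conditions: K2CO3 (1 equiv), 4-methoxybenzyl chloride (1 equiv), DMF, rt
Reagents that add atoms: none
Why: Williamson ether synthesis on a symmetric diol: one equivalent of base and halide should give mainly the mono-ether, no regiochemical question arises because both hydroxyls are equivalent, and unreacted diol and bis-ether are separable and recyclable.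

Step 4
Reactants: 7 2-dodecyl-3-[(4-methoxyphenyl)methoxy]phenol
Product: 8 (6R)-6-dodecyl-6-hydroxy-5-[(4-methoxyphenyl)methoxy]cyclohexa-2,4-dien-1-one
Conditions: (R)-2,2'-diiodyl-1,1'-binaphthyl (0.55 equiv), THF, −20 → 0 °C; aq. NaHCO3
Reagents that add atoms: (R)-2,2'-diiodyl-1,1'-binaphthyl, O=I(=O)c1ccc2ccccc2c1-c1c(I(=O)=O)ccc2ccccc12 (axial configuration not expressed in the SMILES)
Why: Asymmetric hydroxylative phenol dearomatisation by a chiral pentavalent iodine reagent: after ligand exchange of the phenol at iodine an iodyl oxygen should pass intramolecularly to the more substituted ortho carbon, which is activated by both ring oxygens and gives a dienone that cannot tautomerise (as 2-alkylphenols with a free ortho position are known to do), the twofold-symmetric biaryl selecting the face and so setting C6 as R, while the 5-alkoxy group makes the dienone a vinylogous ester and slows its [4+2] dimerisation.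

Step 5
Reactants: 8 (6R)-6-dodecyl-6-hydroxy-5-[(4-methoxyphenyl)methoxy]cyclohexa-2,4-dien-1-one
Product: 10 (4R,5R)-4-hydroxy-5-[(4-methoxyphenyl)methoxy]-5-tridecanoylcyclopent-2-en-1-one, via syn-alkoxy-epoxide 9 (not isolated)
Conditions: DMDO (1.1 equiv, acetone), CH2Cl2, 4 Å MS, −78 → −20 °C; then Zn(OTf)2 (10 mol %), −20 → 0 °C
Reagents that add atoms: dimethyldioxirane, CC1(C)OO1
Why: Proposed new method: the electrophilic dioxirane should attack only the electron-rich enol-ether alkene C4=C5 of 8 (the enone alkene C2=C3 is deactivated) and do so on the face of the C6 hydroxyl, which hydrogen-bonds the oxidant and is far smaller than the dodecyl chain shielding the other face, giving epoxide 9. Zn(OTf)2, held between the syn hydroxyl and the epoxide oxygen, then breaks the C5–O bond towards an oxocarbenium ion stabilised by the benzylic ether oxygen, and the ring carbonyl carbon C1 shifts from C6 to C5 while the C6 hydroxyl collapses to the side-chain ketone (semipinacol 1,2-acyl shift). The closest known reaction types are the Lewis-acid semipinacol rearrangement of 2,3-epoxy alcohols, the acyl-shift rearrangement of α,β-epoxy ketones to 1,3-dicarbonyl compounds, the contraction of cyclohexene oxides to cyclopentyl carbonyl compounds and the Rubottom-type epoxidation of enol ethers, but their combination on an ortho-quinol is without precedent. The cyclopentenone ring is closed not by a cyclisation but by ring contraction, the C1–C5 bond forming as the C1–C6 bond breaks through a three-centre bridged transition state inside the six-membered ring. The quaternary centre (target C1) is set by inversion at C5, the chelate holding the C6 hydroxyl pseudo-axial so that the migrating carbon can only arrive on the face opposite the departing oxygen, and the carbinol (target C2) is set by the face of epoxidation, so the new hydroxyl ends up cis to the acyl branch and trans to the ether oxygen, the absolute sense being relayed from C6, whose own chirality is consumed. The step needs migration of the acyl carbon rather than of the dodecyl group or the C4 hydrogen: chelation of the syn C4 and C6 oxygens puts the C4–H bond in the nodal plane of the cation and denies the dodecyl group the axial alignment it would need, so the choice falls to intrinsic migratory aptitude, where a conjugated acyl carbon is far superior to a primary alkyl group, and an alkyl rather than a silyl enol ether is used so that no Rubottom-type group transfer can quench the cation.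

Step 6
Reactants: 10 (4R,5R)-4-hydroxy-5-[(4-methoxyphenyl)methoxy]-5-tridecanoylcyclopent-2-en-1-one
Product: 11 (4R,5R)-5-[(4-methoxyphenyl)methoxy]-5-tridecanoyl-4-(triethylsilyloxy)cyclopent-2-en-1-one
Conditions: TESOTf, 2,6-lutidine, CH2Cl2, −78 °C
Reagents that add atoms: triethylsilyl trifluoromethanesulfonate, CC[Si](CC)(CC)OS(=O)(=O)C(F)(F)F
Why: Silylation of the secondary allylic hydroxyl with a silyl triflate and a hindered weak base is fast at −78 °C, avoids the basic conditions that could trigger retro-aldol cleavage, and keeps C2 and C5 distinguishable after the reduction, since the corresponding free cis-diol would be meso.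

Step 7
Reactants: 11 (4R,5R)-5-[(4-methoxyphenyl)methoxy]-5-tridecanoyl-4-(triethylsilyloxy)cyclopent-2-en-1-one
Product: 12 1-[(1R,2S,5R)-2-hydroxy-1-[(4-methoxyphenyl)methoxy]-5-(triethylsilyloxy)cyclopent-3-en-1-yl]tridecan-1-one
Conditions: NaBH4, CeCl3·7H2O, MeOH, −78 °C
Reagents that add atoms: none
Why: Luche 1,2-reduction: the CeCl3-activated cyclopentenone carbonyl should react faster than the side-chain ketone flanked by a quaternary carbon, and hydride should arrive on the face of the C1 ether oxygen, anti to both the C2 silyloxy group and the acyl branch (as in the cis-selective Luche reductions of 4-silyloxycyclopent-2-enones), so that the new C5 hydroxyl is cis to the C2 oxygen.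

Step 8
Reactants: 12 1-[(1R,2S,5R)-2-hydroxy-1-[(4-methoxyphenyl)methoxy]-5-(triethylsilyloxy)cyclopent-3-en-1-yl]tridecan-1-one
Product: 13 (1S,4R,5R)-5-[(4-methoxyphenyl)methoxy]-5-tridecanoyl-4-(triethylsilyloxy)cyclopent-2-en-1-yl acetate
Conditions: Ac2O, pyridine, DMAP (cat.), CH2Cl2, 0 °C → rt
Reagents that add atoms: acetic anhydride, CC(=O)OC(C)=O
Why: DMAP-catalysed acylation of the only free hydroxyl, a secondary allylic alcohol, proceeds with retention at C5 and leaves the silyl ether, the benzylic ether and the ketone untouched.

Step 9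
Reactants: 13 (1S,4R,5R)-5-[(4-methoxyphenyl)methoxy]-5-tridecanoyl-4-(triethylsilyloxy)cyclopent-2-en-1-yl acetate
Product: 14 (1S,4R,5R)-5-hydroxy-5-tridecanoyl-4-(triethylsilyloxy)cyclopent-2-en-1-yl acetate
Conditions: DDQ, CH2Cl2/pH 7 phosphate buffer, 0 °C → rt
Reagents that add atoms: none
Why: Oxidative cleavage of the 4-methoxybenzyl ether by DDQ (benzylic hydride abstraction, then hydrolysis) under buffered conditions should free the tertiary C1 hydroxyl without touching the silyl ether, the allylic acetate or the alkene, and the acetate cannot migrate to the new hydroxyl because the two are trans on the five-membered ring.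

Step 10
Reactants: 14 (1S,4R,5R)-5-hydroxy-5-tridecanoyl-4-(triethylsilyloxy)cyclopent-2-en-1-yl acetate
Product: 15 (1S,4R,5S)-4,5-dihydroxy-5-tridecanoylcyclopent-2-en-1-yl acetate (both ring oxygens at C2 and C5 cis to the acyl group, trans to the C1 hydroxyl)
Conditions: HF·pyridine, pyridine, THF, 0 °C
Reagents that add atoms: none
Why: Fluoride-mediated desilylation under buffered, mildly acidic conditions removes the triethylsilyl group while avoiding base, under which the acetyl group could move between the cis-related C5 and C2 oxygens and thereby interconvert the enantiomers of this monoacetate of a meso triol.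

Compound list
1 | 1,3-dimethoxybenzene | COc1cccc(OC)c1 | starting material
2 | 1-bromododecane | CCCCCCCCCCCCBr | starting material
3 | 2,6-dimethoxyphenyllithium | [Li]c1c(OC)cccc1OC | intermediate (not isolated)
4 | 2-dodecyl-1,3-dimethoxybenzene | CCCCCCCCCCCCc1c(OC)cccc1OC | intermediate
5 | 2-dodecylbenzene-1,3-diol | CCCCCCCCCCCCc1c(O)cccc1O | intermediate
6 | 4-methoxybenzyl chloride | COc1ccc(CCl)cc1 | starting material
7 | 2-dodecyl-3-[(4-methoxyphenyl)methoxy]phenol | CCCCCCCCCCCCc1c(O)cccc1OCc1ccc(OC)cc1 | intermediate
8 | (6R)-6-dodecyl-6-hydroxy-5-[(4-methoxyphenyl)methoxy]cyclohexa-2,4-dien-1-one | CCCCCCCCCCCC[C@]1(O)C(=O)C=CC=C1OCc2ccc(OC)cc2 | intermediate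
9 | (1R,2S,6R)-2-dodecyl-2-hydroxy-1-[(4-methoxyphenyl)methoxy]-7-oxabicyclo[4.1.0]hept-4-en-3-one (4,5-epoxide of 8, epoxide oxygen cis to the hydroxyl) | CCCCCCCCCCCC[C@]1(O)C(=O)C=C[C@H]2O[C@@]12OCc3ccc(OC)cc3 | intermediate (not isolated)
10 | (4R,5R)-4-hydroxy-5-[(4-methoxyphenyl)methoxy]-5-tridecanoylcyclopent-2-en-1-one (hydroxyl cis to the acyl group) | CCCCCCCCCCCCC(=O)[C@]1(OCc2ccc(OC)cc2)[C@H](O)C=CC1=O | intermediate
11 | (4R,5R)-5-[(4-methoxyphenyl)methoxy]-5-tridecanoyl-4-(triethylsilyloxy)cyclopent-2-en-1-one | CCCCCCCCCCCCC(=O)[C@]1(OCc2ccc(OC)cc2)[C@H](O[Si](CC)(CC)CC)C=CC1=O | intermediate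
12 | 1-[(1R,2S,5R)-2-hydroxy-1-[(4-methoxyphenyl)methoxy]-5-(triethylsilyloxy)cyclopent-3-en-1-yl]tridecan-1-one (hydroxyl and silyloxy group cis to each other and to the acyl group) | CCCCCCCCCCCCC(=O)[C@]1(OCc2ccc(OC)cc2)[C@H](O[Si](CC)(CC)CC)C=C[C@@H]1O | intermediate
13 | (1S,4R,5R)-5-[(4-methoxyphenyl)methoxy]-5-tridecanoyl-4-(triethylsilyloxy)cyclopent-2-en-1-yl acetate | CCCCCCCCCCCCC(=O)[C@]1(OCc2ccc(OC)cc2)[C@H](O[Si](CC)(CC)CC)C=C[C@@H]1OC(C)=O | intermediate
14 | (1S,4R,5R)-5-hydroxy-5-tridecanoyl-4-(triethylsilyloxy)cyclopent-2-en-1-yl acetate | CCCCCCCCCCCCC(=O)[C@]1(O)[C@H](O[Si](CC)(CC)CC)C=C[C@@H]1OC(C)=O | intermediate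
15 | (1S,4R,5S)-4,5-dihydroxy-5-tridecanoylcyclopent-2-en-1-yl acetate | CCCCCCCCCCCCC(=O)[C@]1(O)[C@H](O)C=C[C@@H]1OC(C)=O | target

Total step count: 10. Longest linear sequence: 10 steps (from 1).

Steps most likely to fail

Step 5 (the step that bears the label). Several processes may intervene:
- the dodecyl group or the C4 hydrogen may migrate instead of the acyl carbon;
- the oxocarbenium ion may lose its benzylic group or be hydrated before any shift, leaving an unrearranged α-hydroxy ketone;
- facial control of the epoxidation may be incomplete, eroding enantiopurity;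
- the dienone may dimerise before it is oxidised.

The fallback uses known chemistry only, sets out from 2 and rejoins the route at 14. It gives up the ring contraction, buys the five-membered ring and lets the C2 stereocentre (chiral pool) control C1 and C5. 2 is converted with Mg in THF into dodecylmagnesium bromide F1 and formylated with DMF to tridecanal F2. Commercially available (4S)-4-hydroxycyclopent-2-en-1-one F3 is silylated (TESCl, imidazole, CH2Cl2) to (4S)-4-(triethylsilyloxy)cyclopent-2-en-1-one F4. Deprotonation with LDA in THF at −78 °C gives lithium (3R)-3-(triethylsilyloxy)cyclopenta-1,4-dien-1-olate F5, which adds to F2 in an aldol reaction to give (4R)-5-(1-hydroxytridecyl)-4-(triethylsilyloxy)cyclopent-2-en-1-one F6. Its configurations at C5 and at the side-chain carbinol do not matter, because oxidation with Dess–Martin periodinane gives the enolised β-diketone (4R)-5-tridecanoyl-4-(triethylsilyloxy)cyclopent-2-en-1-one F7. Hydroxylation of F7 at C5 with DMDO, a standard α-hydroxylation of enolised 1,3-dicarbonyl compounds, should occur anti to the silyloxy group and give (4R,5R)-5-hydroxy-5-tridecanoyl-4-(triethylsilyloxy)cyclopent-2-en-1-one F8. Luche reduction anti to the silyloxy group should then give 1-[(1R,2S,5R)-1,2-dihydroxy-5-(triethylsilyloxy)cyclopent-3-en-1-yl]tridecan-1-one F9, and acetylation of its secondary hydroxyl (Ac2O, pyridine) gives 14, from which step 10 is used unchanged.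

Step 4. The chiral iodane may give insufficient enantioselection, oxygen may be transferred to the unsubstituted ortho carbon (leading on to an ortho-quinone), and the dienone may dimerise. The fallback sets out from 10 and rejoins the route at 13. It moves the origin of absolute configuration to a late enzymatic desymmetrisation, so that 8 of any enantiomeric purity can be used, even racemic material made with an achiral iodyl reagent such as stabilised 2-iodoxybenzoic acid. 10 is reduced without protection (NaBH4, CeCl3·7H2O, MeOH, −78 °C) to meso-1-[2,5-dihydroxy-1-[(4-methoxyphenyl)methoxy]cyclopent-3-en-1-yl]tridecan-1-one (both hydroxyls cis to the acyl group) F10, whose two carbinols are enantiotopic. A lipase with vinyl acetate (immobilised Candida antarctica lipase B or Burkholderia cepacia lipase, chosen by screening for acetylation of the carbinol that becomes C5) should give (1S,4R,5S)-4-hydroxy-5-[(4-methoxyphenyl)methoxy]-5-tridecanoylcyclopent-2-en-1-yl acetate F11. Silylation (TESOTf, 2,6-lutidine, CH2Cl2, −78 °C) then gives 13.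

Step 7. Hydride may be delivered to the wrong face of the ring carbonyl, and the side-chain ketone may be reduced in competition. The fallback sets out from 11 and rejoins the route at 13. Instead of forcing the facial selectivity, the epimeric alcohol is accepted and C5 is corrected by SN2 inversion. The C5-epimeric alcohol 1-[(1R,2R,5R)-2-hydroxy-1-[(4-methoxyphenyl)methoxy]-5-(triethylsilyloxy)cyclopent-3-en-1-yl]tridecan-1-one F12, obtained from the reduction of 11, is submitted to a Mitsunobu reaction with acetic acid (PPh3, DIAD, THF, 0 °C → rt). This installs the acetate with inversion and gives 13 directly, so that step 8 is not needed for this material.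

Further compounds
F1 | step 5 | dodecylmagnesium bromide | CCCCCCCCCCCC[Mg]Br
F2 | step 5 | tridecanal | CCCCCCCCCCCCC=O
F3 | step 5 | (4S)-4-hydroxycyclopent-2-en-1-one (purchased) | O=C1C=C[C@@H](O)C1
F4 | step 5 | (4S)-4-(triethylsilyloxy)cyclopent-2-en-1-one | O=C1C=C[C@@H](O[Si](CC)(CC)CC)C1
F5 | step 5 | lithium (3R)-3-(triethylsilyloxy)cyclopenta-1,4-dien-1-olate | [Li]OC1=C[C@H](O[Si](CC)(CC)CC)C=C1
F6 | step 5 | (4R)-5-(1-hydroxytridecyl)-4-(triethylsilyloxy)cyclopent-2-en-1-one (mixture of epimers at C5 and at the side-chain carbinol) | CCCCCCCCCCCCC(O)C1C(=O)C=C[C@H]1O[Si](CC)(CC)CC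
F7 | step 5 | (4R)-5-tridecanoyl-4-(triethylsilyloxy)cyclopent-2-en-1-one (enolised β-diketone) | CCCCCCCCCCCCC(=O)C1C(=O)C=C[C@H]1O[Si](CC)(CC)CC
F8 | step 5 | (4R,5R)-5-hydroxy-5-tridecanoyl-4-(triethylsilyloxy)cyclopent-2-en-1-one | CCCCCCCCCCCCC(=O)[C@]1(O)[C@H](O[Si](CC)(CC)CC)C=CC1=O
F9 | step 5 | 1-[(1R,2S,5R)-1,2-dihydroxy-5-(triethylsilyloxy)cyclopent-3-en-1-yl]tridecan-1-one | CCCCCCCCCCCCC(=O)[C@]1(O)[C@H](O[Si](CC)(CC)CC)C=C[C@@H]1O
F10 | step 4 | meso-1-[2,5-dihydroxy-1-[(4-methoxyphenyl)methoxy]cyclopent-3-en-1-yl]tridecan-1-one (both hydroxyls cis to the acyl group) | CCCCCCCCCCCCC(=O)[C@]1(OCc2ccc(OC)cc2)[C@H](O)C=C[C@@H]1O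
F11 | step 4 | (1S,4R,5S)-4-hydroxy-5-[(4-methoxyphenyl)methoxy]-5-tridecanoylcyclopent-2-en-1-yl acetate | CCCCCCCCCCCCC(=O)[C@]1(OCc2ccc(OC)cc2)[C@H](O)C=C[C@@H]1OC(C)=O
F12 | step 7 | 1-[(1R,2R,5R)-2-hydroxy-1-[(4-methoxyphenyl)methoxy]-5-(triethylsilyloxy)cyclopent-3-en-1-yl]tridecan-1-one | CCCCCCCCCCCCC(=O)[C@]1(OCc2ccc(OC)cc2)[C@H](O[Si](CC)(CC)CC)C=C[C@H]1O
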